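A direct plan would close the coumarin first, as 4-hydroxy-5-methylcoumarin A1, O-allylate it to A2 and then grow the chain on the core: cross-metathesis with methacrolein to the (E)-enal A3, catalytic asymmetric allylation at C4', a second cross-metathesis to the prenyl carbinol A4 and, last, a singlet-oxygen ene reaction to place the hydroperoxide on C6'.
Its weakest step would be that last photooxygenation: the C6' configuration would rest on 1,3-induction from a homoallylic hydroxyl, for which no dependable directing effect is known. The stereocenter, the choice between secondary and tertiary hydroperoxide and the competing C2'=C3' alkene would all be left to chance on the most advanced material.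
Next would come the two cross-metatheses: with the allylation they would spend three steps adding seven carbons and no stereocenter. The enal-forming one would pair an allyl vinylogous ester with a 1,1-disubstituted enal, both poor partners, with E/Z and homodimer problems.
Finally, the sequence would be linear on the core, so every step, including both stereocenter-forming ones, would consume coumarin-bearing material and would have to spare the Claisen- and nucleophile-prone 4-allyloxycoumarin.

Plan of the new route:
Cuts: C2'=C3' (aldol condensation of an ethyl ketone with a core aldehyde), C4'–H (oxazaborolidine reduction of the enone so formed), C6'–O (amine-catalysed conjugate addition of a protected hydroperoxide to a C8 dienone, done first, on cheap material) and, in the core, C4a–C5 and O4–C1'.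
Ring order: the lactone ring (ring B) is bought ready-made as triacetic acid lactone, and the benzene ring (ring A) is closed onto it afterwards.
Enabling feature: the methyl group on C5, peri to the C4 oxygen. C5, C6, C7, C8 and this methyl form a 4-oxopentenyl chain on C6 of a 4-alkoxy-2-pyranone (the pentaketide pattern of the 5-methylcoumarins), and pyranone C5 (the future C4a) is the nucleophilic end of its vinylogous enolate.
The weak steps do not arise: there is no metathesis and no photooxygenation, both stereocenters are set by catalysts in polar steps, the peroxide is carried as a perketal through three mild steps only, and core and chain are made separately and joined late.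

Key step: step 4

Locants: coumarin atoms O1 to C8a as usual; side chain C1' (OCH2) to C8' (terminal =CH2).
Assumption: the quinine-derived primary amine of step 8 is taken to shield the Re face of the β-carbon of dienone 15, as it does in other conjugate additions to (E)-enones; should the sense be opposite, the quinidine-derived pseudoenantiomer is used and nothing else changes.

Step 1
Reactants: 1 4-hydroxy-6-methyl-2H-pyran-2-one (triacetic acid lactone); 2 2,2-dimethoxyethanol
Product: 3 4-(2,2-dimethoxyethoxy)-6-methyl-2H-pyran-2-one
Conditions: PPh3 (1.2 equiv), diisopropyl azodicarboxylate (1.2 equiv), THF, 0 °C to rt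
Reagents that add atoms: none
Why: Mitsunobu etherification: the 4-hydroxyl of the pyranone is a vinylogous carboxylic acid and is alkylated on oxygen by the phosphonium-activated primary alcohol, which should give the 4-alkoxy-2-pyranone without the C3-alkylation that alkyl halides and base would bring.

Step 2
Reactants: 4 ethyl (2-methyl-1,3-dioxolan-2-yl)acetate
Product: 5 (2-methyl-1,3-dioxolan-2-yl)acetaldehyde
Conditions: iBu2AlH (1.05 equiv), CH2Cl2, −78 °C; MeOH, then aq potassium sodium tartrate (KNaC4H4O6)
Reagents that add atoms: none
Why: Low-temperature partial reduction of an ester by diisobutylaluminium hydride: the tetrahedral aluminium alkoxide survives at −78 °C and releases the aldehyde only on work-up, while the dioxolane keeps the ketone (the future C5 with its methyl group) masked.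

Step 3
Reactants: 3 4-(2,2-dimethoxyethoxy)-6-methyl-2H-pyran-2-one; 5 (2-methyl-1,3-dioxolan-2-yl)acetaldehyde
Product: 6 1-[4-(2,2-dimethoxyethoxy)-2-oxo-2H-pyran-6-yl]-3-(2-methyl-1,3-dioxolan-2-yl)propan-2-yl acetate (racemic)
Conditions: LiN(iPr)2 (1.05 equiv), THF, −78 °C; 5 (1.2 equiv), −78 °C; Ac2O (1.5 equiv), −78 to 0 °C
Reagents that add atoms: acetic anhydride, CC(=O)OC(C)=O
Why: Vinylogous aldol addition: lithium diisopropylamide deprotonates the 6-methyl group, whose anion is conjugated with the lactone carbonyl, this carbon (the future C8) adds to the aldehyde, and the alkoxide is acetylated in the flask to provide the leaving group for step 4; the carbinol center is racemic and is erased in that step.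

Step 4
Reactants: 6 1-[4-(2,2-dimethoxyethoxy)-2-oxo-2H-pyran-6-yl]-3-(2-methyl-1,3-dioxolan-2-yl)propan-2-yl acetate
Product: 9 4-(2,2-dimethoxyethoxy)-5-methyl-2H-chromen-2-one, via keto acetate 7 (not isolated), via enone 8 (not isolated)
Conditions: pyridinium p-toluenesulfonate (0.3 equiv), acetone/H2O 20:1, 50 °C; evaporate; DBU (3 equiv), toluene (0.02 M), 70 °C
Reagents that add atoms: none
Why: Proposed new method: after ketal exchange to 7, DBU expels acetate (E1cB) to give enone 8, whose C8 methylene, vinylogous to both the lactone and the enone carbonyl, is deprotonated to a trienolate that can place negative charge on pyranone C5 (future C4a) while the side-chain carbonyl (future C5) stays a ketone; bond formation between these two atoms, readable as a vinylogous aldol addition or as a disrotatory six-electron electrocyclization of the 1-oxidohexatriene C5(O−)=C6–C7=C8–C8a=C4a, is followed by loss of water through the acidic C4a–H, which makes ring A aromatic and leaves the pyranone as the lactone ring of the coumarin. The closest known reaction types are the biomimetic aldol aromatization of pyranone-masked polyketides to coumarins and resorcylates and the oxyanion-accelerated electrocyclization of trienolates; what has not been shown is closure onto C5 of an intact 4-alkoxy-2-pyranone with an enone in place of a 1,3-diketone side chain. Ring A closes in the 6-(enolendo)-exo-trig mode at the ketone carbonyl. No stereocenter is formed, and the E/Z isomers of 8 interconvert through the C8 anion, so all of them should funnel into the one aromatic product. The step needs C5 over C3 of the pyranone and ring closure over intermolecular Michael addition: only C5 can reach the ketone through a six-membered ring, and high dilution holds back the intermolecular path. The methyl group must end peri to the C4 oxygen because the ketone carbon that carries it is the atom that bonds to C4a.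

Step 5
Reactants: 9 4-(2,2-dimethoxyethoxy)-5-methyl-2H-chromen-2-one
Product: 10 [(5-methyl-2-oxo-2H-chromen-4-yl)oxy]acetaldehyde
Conditions: CF3CO2H/H2O/CHCl3 2:1:4, 40 °C; dried azeotropically and used crude
Reagents that add atoms: water, O
Why: Acid-catalysed hydrolysis of a dimethyl acetal: the electron-poor α-aryloxy acetal, slow enough to survive the pyridinium salt of step 4, is cleaved by the stronger aqueous acid, to which the coumarin ether and lactone are stable.

Step 6
Reactants: 11 2,3-dimethylbut-2-ene
Product: 12 2-hydroperoxy-2-methoxypropane (2-methoxyprop-2-yl hydroperoxide)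
Conditions: O3, CH2Cl2/MeOH 4:1, −78 °C; N2 purge; kept cold and used as a titrated solution
Reagents that add atoms: ozone, [O-][O+]=O; methanol, CO
Why: Ozonolysis in methanol (Criegee mechanism): the primary ozonide of the tetrasubstituted alkene fragments to acetone and acetone carbonyl oxide, which methanol traps as the α-methoxy hydroperoxide, a hydroperoxide that carries its own acid-labile protecting group.

Step 7
Reactants: 13 methacrolein; 14 dimethyl (2-oxobutyl)phosphonate
Product: 15 (4E)-6-methylhepta-4,6-dien-3-one
Conditions: LiCl (1.2 equiv), iPr2NEt (1.1 equiv), MeCN, 0 °C to rt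
Reagents that add atoms: none
Why: Horner–Wadsworth–Emmons olefination under Masamune–Roush conditions: the stabilised phosphonate anion and the unhindered aldehyde should give the (E)-enone, and the mild base spares the polymerisable dienone.

Step 8
Reactants: 15 (4E)-6-methylhepta-4,6-dien-3-one; 12 2-hydroperoxy-2-methoxypropane
Product: 16 (5S)-5-[(2-methoxypropan-2-yl)peroxy]-6-methylhept-6-en-3-one
Conditions: 9-amino-9-deoxy-epi-quinine (10 mol%), 2-fluorobenzoic acid (20 mol%), 12 (2 equiv), toluene, 0 °C to rt
Reagents that add atoms: none
Why: Asymmetric conjugate peroxidation of an α,β-unsaturated ketone by iminium catalysis: the primary amine of the cinchona catalyst condenses with the ethyl ketone, and its protonated quinuclidine hydrogen-bonds the hydroperoxide and delivers it to the Si face of C5, the β-carbon next to the iminium rather than the remote terminal methylene, which should set C5 (the future C6') as S; the weak acid co-catalyst spares the perketal and disfavours closure of the adduct to the epoxide.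

Step 9
Reactants: 16 (5S)-5-[(2-methoxypropan-2-yl)peroxy]-6-methylhept-6-en-3-one; 10 [(5-methyl-2-oxo-2H-chromen-4-yl)oxy]acetaldehyde
Product: 18 4-{[(2E,6S)-6-[(2-methoxypropan-2-yl)peroxy]-3,7-dimethyl-4-oxoocta-2,7-dien-1-yl]oxy}-5-methyl-2H-chromen-2-one, via aldol adduct 17 (not isolated)
Conditions: (c-C6H11)2BCl (1.3 equiv), Et3N (1.5 equiv), Et2O, −78 to 0 °C; 10 (1.2 equiv) in CH2Cl2, −78 to −20 °C; pH 7 buffer, MeOH, 30% H2O2, 0 °C; crude 17: MeSO2Cl (1.5 equiv), Et3N (4 equiv), CH2Cl2, 0 °C to rt
Reagents that add atoms: none
Why: Boron-mediated aldol addition followed by mesylation and E1cB elimination, that is an aldol condensation: dicyclohexylboron chloride and triethylamine should enolise the ketone on its unbranched ethyl side and not at the methylene next to the branched perketal carbon, the enolate adds to the aldehyde, and all four diastereomers of 17 converge on the thermodynamically preferred (E)-2-methyl enone, which fixes the C2'=C3' geometry.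

Step 10
Reactants: 18 4-{[(2E,6S)-6-[(2-methoxypropan-2-yl)peroxy]-3,7-dimethyl-4-oxoocta-2,7-dien-1-yl]oxy}-5-methyl-2H-chromen-2-one
Product: 19 4-{[(2E,4S,6S)-4-hydroxy-6-[(2-methoxypropan-2-yl)peroxy]-3,7-dimethylocta-2,7-dien-1-yl]oxy}-5-methyl-2H-chromen-2-one
Conditions: (R)-2-methyl-CBS-oxazaborolidine (0.3 equiv), catecholborane (1.8 equiv), toluene/CH2Cl2, −78 °C; MeOH, pH 7 buffer
Reagents that add atoms: none
Why: Corey–Bakshi–Shibata reduction: the (R)-oxazaborolidine binds the ketone with the alkenyl group as the large substituent and catecholborane delivers hydride to the Re face of the carbonyl, which should set C4' as S by catalyst control (1,3-anti to C6') with 1,2-selectivity; the lactone, the perketal and the 1,1-disubstituted alkene are not expected to react with catecholborane at −78 °C.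

Step 11
Reactants: 19 4-{[(2E,4S,6S)-4-hydroxy-6-[(2-methoxypropan-2-yl)peroxy]-3,7-dimethylocta-2,7-dien-1-yl]oxy}-5-methyl-2H-chromen-2-one
Product: 20 4-{[(2E,4S,6S)-6-hydroperoxy-4-hydroxy-3,7-dimethylocta-2,7-dien-1-yl]oxy}-5-methyl-2H-chromen-2-one (target)
Conditions: AcOH/THF/H2O 4:2:1, rt; cold silica chromatography, no metal tools
Reagents that add atoms: none
Why: Acid-catalysed hydrolysis of a monoperoxyketal: aqueous acetic acid protonates the methoxy group of the 2-methoxyprop-2-yl unit, which leaves as acetone and methanol and frees the hydroperoxide without touching the C6'–O or O–O bond, so C6' keeps its configuration.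

## Compound list
1 | 4-hydroxy-6-methyl-2H-pyran-2-one (triacetic acid lactone) | Cc1cc(O)cc(=O)o1 | starting material
2 | 2,2-dimethoxyethanol | COC(CO)OC | starting material
3 | 4-(2,2-dimethoxyethoxy)-6-methyl-2H-pyran-2-one | COC(COc1cc(C)oc(=O)c1)OC | intermediate
4 | ethyl (2-methyl-1,3-dioxolan-2-yl)acetate | CCOC(=O)CC1(C)OCCO1 | starting material
5 | (2-methyl-1,3-dioxolan-2-yl)acetaldehyde | O=CCC1(C)OCCO1 | intermediate
6 | 1-[4-(2,2-dimethoxyethoxy)-2-oxo-2H-pyran-6-yl]-3-(2-methyl-1,3-dioxolan-2-yl)propan-2-yl acetate (racemic) | COC(COc1cc(CC(OC(C)=O)CC2(C)OCCO2)oc(=O)c1)OC | intermediate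
7 | 1-[4-(2,2-dimethoxyethoxy)-2-oxo-2H-pyran-6-yl]-4-oxopentan-2-yl acetate (racemic) | COC(COc1cc(CC(OC(C)=O)CC(C)=O)oc(=O)c1)OC | intermediate
8 | 4-(2,2-dimethoxyethoxy)-6-[(2E)-4-oxopent-2-en-1-yl]-2H-pyran-2-one | COC(COc1cc(C/C=C/C(C)=O)oc(=O)c1)OC | intermediate
9 | 4-(2,2-dimethoxyethoxy)-5-methyl-2H-chromen-2-one | COC(COc1cc(=O)oc2cccc(C)c12)OC | intermediate
10 | [(5-methyl-2-oxo-2H-chromen-4-yl)oxy]acetaldehyde | O=CCOc1cc(=O)oc2cccc(C)c12 | intermediate
11 | 2,3-dimethylbut-2-ene | CC(C)=C(C)C | starting material
12 | 2-hydroperoxy-2-methoxypropane | COC(C)(C)OO | intermediate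
13 | methacrolein (2-methylprop-2-enal) | C=C(C)C=O | starting material
14 | dimethyl (2-oxobutyl)phosphonate | CCC(=O)CP(=O)(OC)OC | starting material
15 | (4E)-6-methylhepta-4,6-dien-3-one | CCC(=O)/C=C/C(C)=C | intermediate
16 | (5S)-5-[(2-methoxypropan-2-yl)peroxy]-6-methylhept-6-en-3-one | C=C(C)[C@H](CC(=O)CC)OOC(C)(C)OC | intermediate
17 | 4-{[(6S)-2-hydroxy-6-[(2-methoxypropan-2-yl)peroxy]-3,7-dimethyl-4-oxooct-7-en-1-yl]oxy}-5-methyl-2H-chromen-2-one (mixture at C2' and C3') | C=C(C)[C@H](CC(=O)C(C)C(O)COc1cc(=O)oc2cccc(C)c12)OOC(C)(C)OC | intermediate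
18 | 4-{[(2E,6S)-6-[(2-methoxypropan-2-yl)peroxy]-3,7-dimethyl-4-oxoocta-2,7-dien-1-yl]oxy}-5-methyl-2H-chromen-2-one | C=C(C)[C@H](CC(=O)/C(C)=C/COc1cc(=O)oc2cccc(C)c12)OOC(C)(C)OC | intermediate
19 | 4-{[(2E,4S,6S)-4-hydroxy-6-[(2-methoxypropan-2-yl)peroxy]-3,7-dimethylocta-2,7-dien-1-yl]oxy}-5-methyl-2H-chromen-2-one | C=C(C)[C@H](C[C@H](O)/C(C)=C/COc1cc(=O)oc2cccc(C)c12)OOC(C)(C)OC | intermediate
20 | 4-{[(2E,4S,6S)-6-hydroperoxy-4-hydroxy-3,7-dimethylocta-2,7-dien-1-yl]oxy}-5-methyl-2H-chromen-2-one | C=C(C)[C@H](C[C@H](O)/C(C)=C/COc1cc(=O)oc2cccc(C)c12)OO | target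

Total step count: 11. Longest linear sequence: 7 steps (1 or 2, then 3, 4, 5, 9, 10, 11).

Steps most likely to fail:

Step 4 (closure of ring A). The acetate may leave but the trienolate may fail to close at pyranone C5, or the amidine base may open the pyranone ring. The fallback uses known chemistry and closes ring B last instead. It sets out from 2: Mitsunobu esterification with commercial 2-hydroxy-6-methylbenzoic acid (PPh3, diisopropyl azodicarboxylate, THF) would give 2,2-dimethoxyethyl 2-hydroxy-6-methylbenzoate F1. Heating F1 with ketenylidenetriphenylphosphorane (Ph3P=C=C=O, toluene, 110 °C) acylates the phenol, and the ester ylide so formed closes the lactone ring by intramolecular Wittig olefination of the ester carbonyl. The route is rejoined at 9.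

Step 8 (hydroperoxide addition). The hydroperoxide may add at the terminal methylene (1,6) instead of at C5, the perketal may be cleaved by the acid co-catalyst, or the facial selectivity may be poor. The fallback makes the C–O bond by SN2 displacement with inversion instead of conjugate addition. It sets out from 12, which then serves as the nucleophile, and from commercial propanal and 3-methylbut-3-en-2-one, and runs as follows:
- Aldol addition (LiN(iPr)2, THF, −78 °C) would give racemic 5-hydroxy-2-methylhept-1-en-3-one F2.
- Silylation (tBuMe2SiCl, imidazole) would give 5-[(tert-butyldimethylsilyl)oxy]-2-methylhept-1-en-3-one F3.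
- Corey–Bakshi–Shibata reduction with the (S)-oxazaborolidine and catecholborane would give (3R)-5-[(tert-butyldimethylsilyl)oxy]-2-methylhept-1-en-3-ol F4.
- Mesylation (MeSO2Cl, Et3N, −20 °C) would give (3R)-5-[(tert-butyldimethylsilyl)oxy]-2-methylhept-1-en-3-yl methanesulfonate F5.
- Displacement by the potassium salt of 12 (KOtBu, DMF, 0 °C) with inversion would give tert-butyl({(5S)-5-[(2-methoxypropan-2-yl)peroxy]-6-methylhept-6-en-3-yl}oxy)dimethylsilane F6.
- Bu4NF would give (5S)-5-[(2-methoxypropan-2-yl)peroxy]-6-methylhept-6-en-3-ol F7.
- Dess–Martin oxidation rejoins the route at 16.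

Step 9 (fragment union). The boron reagent may also enolise 16 at the methylene next to the perketal carbon, followed by β-elimination of the perketal, or the elimination may give E/Z mixtures. The fallback reverses the order of events. It sets out from 15 and 10: the same boron aldol and mesylation–elimination sequence, now on a ketone with a single enolisable α-carbon, would give 4-{[(5E)-2-hydroxy-3,7-dimethyl-4-oxoocta-5,7-dien-1-yl]oxy}-5-methyl-2H-chromen-2-one F8 and from it 4-{[(2E,5E)-3,7-dimethyl-4-oxoocta-2,5,7-trien-1-yl]oxy}-5-methyl-2H-chromen-2-one F9. Conjugate addition of 12 under the conditions of step 8, at the α-unsubstituted C5'=C6' arm, rejoins the route at 18.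

## Further compounds
F1 | step 4 | 2,2-dimethoxyethyl 2-hydroxy-6-methylbenzoate | COC(COC(=O)c1c(C)cccc1O)OC
F2 | step 8 | 5-hydroxy-2-methylhept-1-en-3-one (racemic) | C=C(C)C(=O)CC(O)CC
F3 | step 8 | 5-[(tert-butyldimethylsilyl)oxy]-2-methylhept-1-en-3-one (racemic) | C=C(C)C(=O)CC(CC)O[Si](C)(C)C(C)(C)C
F4 | step 8 | (3R)-5-[(tert-butyldimethylsilyl)oxy]-2-methylhept-1-en-3-ol (mixture at C5) | C=C(C)[C@H](O)CC(CC)O[Si](C)(C)C(C)(C)C
F5 | step 8 | (3R)-5-[(tert-butyldimethylsilyl)oxy]-2-methylhept-1-en-3-yl methanesulfonate (mixture at C5) | C=C(C)[C@H](OS(C)(=O)=O)CC(CC)O[Si](C)(C)C(C)(C)C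
F6 | step 8 | tert-butyl({(5S)-5-[(2-methoxypropan-2-yl)peroxy]-6-methylhept-6-en-3-yl}oxy)dimethylsilane (mixture at C3) | C=C(C)[C@H](CC(CC)O[Si](C)(C)C(C)(C)C)OOC(C)(C)OC
F7 | step 8 | (5S)-5-[(2-methoxypropan-2-yl)peroxy]-6-methylhept-6-en-3-ol (mixture at C3) | C=C(C)[C@H](CC(O)CC)OOC(C)(C)OC
F8 | step 9 | 4-{[(5E)-2-hydroxy-3,7-dimethyl-4-oxoocta-5,7-dien-1-yl]oxy}-5-methyl-2H-chromen-2-one (mixture of diastereomers) | C=C(C)/C=C/C(=O)C(C)C(O)COc1cc(=O)oc2cccc(C)c12
F9 | step 9 | 4-{[(2E,5E)-3,7-dimethyl-4-oxoocta-2,5,7-trien-1-yl]oxy}-5-methyl-2H-chromen-2-one | C=C(C)/C=C/C(=O)/C(C)=C/COc1cc(=O)oc2cccc(C)c12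
A1 | direct plan | 4-hydroxy-5-methyl-2H-chromen-2-one | Cc1cccc2oc(=O)cc(O)c12
A2 | direct plan | 5-methyl-4-(prop-2-en-1-yloxy)-2H-chromen-2-one | C=CCOc1cc(=O)oc2cccc(C)c12
A3 | direct plan | (2E)-2-methyl-4-[(5-methyl-2-oxo-2H-chromen-4-yl)oxy]but-2-enal | O=C/C(C)=C/COc1cc(=O)oc2cccc(C)c12
A4 | direct plan | 4-{[(2E,4S)-4-hydroxy-3,7-dimethylocta-2,6-dien-1-yl]oxy}-5-methyl-2H-chromen-2-one | CC(C)=CC[C@H](O)/C(C)=C/COc1cc(=O)oc2cccc(C)c12
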